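**Assumptions (one line):** 2‑C‑methyl‑D‑ribono‑1,4‑lactone and dimethyl (R)‑2‑methylsuccinate are purchasable, and the angelate is installed last to avoid angelate→tiglate isomerisation.

## Retrosynthetic overview
1. Target ⇒ C8‑alcohol (angelate added last) ⇒ 10‑membered carbocycle plus trans α‑methylene‑γ‑lactone, formed together in one step by intramolecular photoredox/Cr allylation of a C6 aldehyde with a (Z)‑2‑(bromomethyl)enoate (C6–C7 bond).
2. The acyclic precursor ⇒ C2–C3 aldol (Felkin, syn, C4 controls C3) of a methyl ketone with (R)‑4‑silyloxy‑2‑methylbutanal.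
3. The methyl ketone supplies C1, C7–C10, with C10 (R) and C8 (S) taken from 2‑C‑methyl‑D‑ribonolactone (C9 deoxygenated). The C4 methyl centre comes from (R)‑methylsuccinate.
4. The only ring formed is the lactone/10‑ring pair in Step 19; the ribonolactone ring is temporary and opened in Step 4.

## Route

**Step 1**
Reactants: 1, 2‑C‑methyl‑D‑ribono‑1,4‑lactone
Product: 2, 5‑O‑TES lactone
Conditions: TESCl, imidazole, DMF, 0 °C
Reagents that add atoms: TESCl, CC[Si](Cl)(CC)CC
Why: The primary 5‑OH is silylated selectively over the hindered secondary and tertiary OH groups (silyl ether formation); no stereocentre is touched.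

**Step 2**
Reactants: 2
Product: 3, 3‑O‑(phenoxythiocarbonyl) ester
Conditions: PhOC(S)Cl, pyridine, DMAP (cat.), MeCN, 0 °C → rt
Reagents that add atoms: phenyl chlorothionoformate, S=C(Cl)Oc1ccccc1
Why: The secondary 3‑OH is acylated while the tertiary 2‑OH stays free, giving the Barton–McCombie radical precursor.

**Step 3**
Reactants: 3
Product: 4, 3‑deoxy lactone
Conditions: (TMS)3SiH, AIBN, PhMe, 80 °C
Reagents that add atoms: none (H only)
Why: Barton–McCombie deoxygenation removes the future C9 oxygen; the radical is at a CH2 position, so the C10 and C8 centres are unaffected.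

**Step 4**
Reactants: 4
Product: 5, Weinreb amide with free C8‑OH and C10‑OH
Conditions: MeNH(OMe)·HCl, AlMe3, CH2Cl2, 0 °C → rt
Reagents that add atoms: N,O‑dimethylhydroxylamine, CONC
Why: Al‑amide opening of the temporary lactone (Weinreb amidation) unmasks C8‑OH and sets C1 at the acyl oxidation level.

**Step 5**
Reactants: 5
Product: 6, C8‑O‑TBDPS ether
Conditions: TBDPSCl, imidazole, DMAP, DMF, 50 °C
Reagents that add atoms: TBDPSCl, CC(C)(C)[Si](Cl)(c1ccccc1)c1ccccc1
Why: Only the secondary C8‑OH is silylated; the tertiary alcohol is too hindered.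

**Step 6**
Reactants: 6
Product: 7, methyl ketone (C1=O, C2 = CH3)
Conditions: MeMgBr (3 equiv), THF, 0 °C
Reagents that add atoms: MeMgBr, C[Mg]Br
Why: Weinreb ketone synthesis stops at the ketone and leaves the silyl ethers intact.

**Step 7**
Reactants: 7
Product: 8, C10 acetate
Conditions: Ac2O, DMAP, Et3N, MeCN, 50 °C
Reagents that add atoms: Ac2O, CC(=O)OC(C)=O
Why: Nucleophilic acylation of the tertiary α‑hydroxy ketone installs the C10 OAc with retention (no bond to C10 is broken).

**Step 8**
Reactants: 9, dimethyl (R)‑2‑methylsuccinate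
Product: 10, (R)‑2‑methylbutane‑1,4‑diol
Conditions: LiAlH4, THF, 0 °C → rt
Reagents that add atoms: none
Why: Ester reduction leaves the α‑methyl stereocentre untouched; this is the C4 source.

**Step 9**
Reactants: 10
Product: 11, (R)‑4‑OTBS‑2‑methylbutan‑1‑ol
Conditions: TBSCl (1.0 equiv), imidazole, CH2Cl2, 0 °C
Reagents that add atoms: TBSCl, CC(C)(C)[Si](C)(C)Cl
Why: The less hindered 4‑OH (future C6‑O) is silylated preferentially; the minor regioisomer is removed by chromatography.

**Step 10**
Reactants: 11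
Product: 12, (R)‑4‑OTBS‑2‑methylbutanal
Conditions: DMP, NaHCO3, CH2Cl2, 0 °C
Reagents that add atoms: none
Why: Buffered Dess–Martin oxidation gives the α‑methyl aldehyde without epimerisation.

**Step 11**
Reactants: 8 and 12
Product: 13, syn β‑hydroxy ketone
Conditions: Cy2BCl, Et3N, Et2O, −78 → 0 °C; add 12; H2O2, pH 7 buffer work‑up
Reagents that add atoms: none (the boron is removed in the work‑up)
Why: Boron aldol at the only enolisable site (C2, since C10 is quaternary); the new C3 centre follows Felkin–Anh control from C4, giving 3,4‑syn (3R,4R).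

**Step 12**
Reactants: 13
Product: 14, C3‑OMe ether
Conditions: Me3O+BF4−, proton sponge, CH2Cl2, rt
Reagents that add atoms: trimethyloxonium tetrafluoroborate, C[O+](C)C.F[B-](F)(F)F
Why: Non‑basic O‑methylation of the β‑hydroxy ketone avoids retro‑aldol and elimination.

**Step 13**
Reactants: 14
Product: 15, free C7 primary alcohol
Conditions: PPTS, MeOH/CH2Cl2, 0 °C
Reagents that add atoms: none
Why: Acid methanolysis cleaves the primary TES ether selectively over primary TBS and secondary TBDPS.

**Step 14**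
Reactants: 15
Product: 16, C7 aldehyde (α‑silyloxy)
Conditions: DMP, NaHCO3, CH2Cl2, 0 °C; crude used immediately
Reagents that add atoms: none
Why: Mild oxidation gives the aldehyde needed for the Baylis–Hillman reaction; buffering limits epimerisation at C8.

**Step 15**
Reactants: 16
Product: 17, Baylis–Hillman adduct at C7 (C7 epimers)
Conditions: methyl acrylate (neat), DABCO, rt, 3–4 d
Reagents that add atoms: methyl acrylate, C=CC(=O)OC
Why: Morita–Baylis–Hillman reaction builds the C11–C13/C12 unit; the C7 carbinol centre is destroyed in the next step.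

**Step 16**
Reactants: 17
Product: 18, (Z)‑2‑(bromomethyl)enoate (C7=C11, C13–Br)
Conditions: NBS, Me2S, CH2Cl2, −20 → 0 °C
Reagents that add atoms: NBS, O=C1CCC(=O)N1Br
Why: Corey–Kim‑type SN2′ bromination converts the allylic alcohol to the (Z)‑allylic bromide needed for chromium allylation.

**Step 17**
Reactants: 18
Product: 19, free C6 primary alcohol
Conditions: CSA (0.1 equiv), MeOH/CH2Cl2, 0 °C
Reagents that add atoms: none
Why: Acidic methanolysis removes the primary TBS and leaves the secondary TBDPS ether.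

**Step 18**
Reactants: 19
Product: 20, C6 aldehyde
Conditions: DMP, NaHCO3, CH2Cl2, 0 °C
Reagents that add atoms: none
Why: Gives the electrophile for the ring closure; the allylic bromide and enoate survive.

**Step 19**
Reactants: 20
Product: 21, 8‑O‑TBDPS ether (10‑ring plus trans lactone)
Conditions: CrCl3 (20 mol%), 4CzIPN (2 mol%), Hantzsch ester (2 equiv), MeCN/THF 1:1, 2 mM (syringe‑pump addition), blue LEDs, 25 °C, 12 h; then TsOH·H2O (cat.), CH2Cl2, rt
Reagents that add atoms: none (the OMe is lost as MeOH on lactonisation)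
Why: Proposed new method: photoreduced 4CzIPN (quenched by Hantzsch ester) reduces Cr(III) to Cr(II), which converts the allylic bromide into an allyl‑Cr(III) species that adds through its γ‑carbon (C7) to the C6 aldehyde via a chair Zimmerman–Traxler transition state, closing the 10‑ring; the Cr(III) alkoxide is protonated, turning over Cr, and acid lactonisation onto C12 gives the lactone. The closest known chemistry is stoichiometric intramolecular Nozaki–Hiyama–Kishi allylation macrocyclisation used for germacranolides, combined with intermolecular Cr/photoredox catalytic allylation; the anti‑selective allylation gives the trans‑fused lactone, with C6/C7 configuration directed by the ring conformation set by C3, C4, C8 and C10.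

**Step 20**
Reactants: 21
Product: 22, 8‑hydroxy lactone
Conditions: HF·pyridine, THF/pyridine 1:1, 40 °C
Reagents that add atoms: none
Why: Fluoride removes the TBDPS group; the ketone, acetate, methyl ether and α‑methylene lactone are inert to it.

**Step 21**
Reactants: 22
Product: 23, target
Conditions: angelic acid, 2,4,6‑Cl3C6H2COCl, Et3N, THF; then 22, DMAP, PhMe, rt
Reagents that add atoms: angelic acid, OC(=O)/C(C)=C\C (the trichlorobenzoyl chloride is only an activator)
Why: Yamaguchi esterification of the secondary C8‑OH with preserved (Z)‑geometry; the hindered tertiary centres are not acylated.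

## Compound list
1 | 2‑C‑methyl‑D‑ribono‑1,4‑lactone, (3R,4R,5R)‑3,4‑dihydroxy‑5‑(hydroxymethyl)‑3‑methyloxolan‑2‑one | C[C@@]1(O)[C@H](O)[C@@H](CO)OC1=O | starting material
2 | 5‑O‑TES lactone | C[C@@]1(O)[C@H](O)[C@@H](CO[Si](CC)(CC)CC)OC1=O | intermediate
3 | 3‑O‑phenoxythiocarbonyl lactone | C[C@@]1(O)[C@H](OC(=S)Oc2ccccc2)[C@@H](CO[Si](CC)(CC)CC)OC1=O | intermediate
4 | (3R,5S)‑3‑hydroxy‑3‑methyl‑5‑(TESOCH2)oxolan‑2‑one | C[C@@]1(O)C[C@@H](CO[Si](CC)(CC)CC)OC1=O | intermediate
5 | (2R,4S)‑2,4‑dihydroxy‑N‑methoxy‑N,2‑dimethyl‑5‑(TESO)pentanamide | CON(C)C(=O)[C@](C)(O)C[C@H](O)CO[Si](CC)(CC)CC | intermediate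
6 | 4‑O‑TBDPS analogue of 5 | CON(C)C(=O)[C@](C)(O)C[C@H](O[Si](c1ccccc1)(c1ccccc1)C(C)(C)C)CO[Si](CC)(CC)CC | intermediate
7 | (3R,5S)‑5‑(TBDPSO)‑3‑hydroxy‑3‑methyl‑6‑(TESO)hexan‑2‑one | CC(=O)[C@](C)(O)C[C@H](O[Si](c1ccccc1)(c1ccccc1)C(C)(C)C)CO[Si](CC)(CC)CC | intermediate
8 | acetate of 7 (C10‑OAc) | CC(=O)[C@](C)(OC(C)=O)C[C@H](O[Si](c1ccccc1)(c1ccccc1)C(C)(C)C)CO[Si](CC)(CC)CC | intermediate
9 | dimethyl (2R)‑2‑methylbutanedioate | COC(=O)[C@H](C)CC(=O)OC | starting material
10 | (2R)‑2‑methylbutane‑1,4‑diol | OC[C@H](C)CCO | intermediate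
11 | (2R)‑4‑(TBSO)‑2‑methylbutan‑1‑ol | OC[C@H](C)CCO[Si](C)(C)C(C)(C)C | intermediate
12 | (2R)‑4‑(TBSO)‑2‑methylbutanal | O=C[C@H](C)CCO[Si](C)(C)C(C)(C)C | intermediate
13 | aldol adduct (3R,4R,8S,10R; C6‑OTBS, C3‑OH, C1 ketone, C10‑OAc, C8‑OTBDPS, C7‑OTES) | CC(C)(C)[Si](C)(C)OCC[C@@H](C)[C@H](O)CC(=O)[C@](C)(OC(C)=O)C[C@H](O[Si](c1ccccc1)(c1ccccc1)C(C)(C)C)CO[Si](CC)(CC)CC | intermediate
14 | C3‑OMe ether of 13 | CC(C)(C)[Si](C)(C)OCC[C@@H](C)[C@H](OC)CC(=O)[C@](C)(OC(C)=O)C[C@H](O[Si](c1ccccc1)(c1ccccc1)C(C)(C)C)CO[Si](CC)(CC)CC | intermediate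
15 | C7 primary alcohol | CC(C)(C)[Si](C)(C)OCC[C@@H](C)[C@H](OC)CC(=O)[C@](C)(OC(C)=O)C[C@H](O[Si](c1ccccc1)(c1ccccc1)C(C)(C)C)CO | intermediate
16 | C7 aldehyde | CC(C)(C)[Si](C)(C)OCC[C@@H](C)[C@H](OC)CC(=O)[C@](C)(OC(C)=O)C[C@H](O[Si](c1ccccc1)(c1ccccc1)C(C)(C)C)C=O | intermediate
17 | Baylis–Hillman adduct (C7 epimers) | CC(C)(C)[Si](C)(C)OCC[C@@H](C)[C@H](OC)CC(=O)[C@](C)(OC(C)=O)C[C@H](O[Si](c1ccccc1)(c1ccccc1)C(C)(C)C)C(O)C(=C)C(=O)OC | intermediate
18 | (Z)‑allylic bromide enoate | CC(C)(C)[Si](C)(C)OCC[C@@H](C)[C@H](OC)CC(=O)[C@](C)(OC(C)=O)C[C@H](O[Si](c1ccccc1)(c1ccccc1)C(C)(C)C)/C=C(\CBr)C(=O)OC | intermediate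
19 | C6 primary alcohol | OCC[C@@H](C)[C@H](OC)CC(=O)[C@](C)(OC(C)=O)C[C@H](O[Si](c1ccccc1)(c1ccccc1)C(C)(C)C)/C=C(\CBr)C(=O)OC | intermediate
20 | C6 aldehyde (cyclisation precursor) | O=CC[C@@H](C)[C@H](OC)CC(=O)[C@](C)(OC(C)=O)C[C@H](O[Si](c1ccccc1)(c1ccccc1)C(C)(C)C)/C=C(\CBr)C(=O)OC | intermediate
21 | 8‑O‑TBDPS derivative of the target skeleton (no angeloyl) | C=C1C(=O)O[C@@H]2C[C@@H](C)[C@H](OC)CC(=O)[C@](C)(OC(C)=O)C[C@H](O[Si](c3ccccc3)(c3ccccc3)C(C)(C)C)[C@@H]12 | intermediate
22 | 8‑hydroxy (desangeloyl) derivative of the target | C=C1C(=O)O[C@@H]2C[C@@H](C)[C@H](OC)CC(=O)[C@](C)(OC(C)=O)C[C@H](O)[C@@H]12 | intermediate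
23 | target | C=C1C(=O)O[C@@H]2C[C@@H](C)[C@H](OC)CC(=O)[C@](C)(OC(C)=O)C[C@H](OC(=O)/C(C)=C\C)[C@@H]12 | target

**Total steps:** 21. **Longest linear sequence:** 18 (Steps 1–7, then 11–21).

## Three steps most likely to fail
1. **Step 19 (proposed new photoredox/Cr macrocyclisation).** Risks are oligomerisation, direct photoreduction of the allylic bromide, and wrong C6/C7 diastereoselectivity.
   - Fallback: build the trans lactone first by known intermolecular Cr(II) or Zn Barbier allylation of a C6 aldehyde (with C3 carried as a dimethyl acetal). Then unmask the C3 aldehyde and close the ring by high‑dilution macro‑aldol at C2–C3, followed by C3 O‑methylation.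
2. **Step 11 (boron aldol).** The enolate is hindered and Felkin selectivity with an α‑methyl aldehyde lacking β‑oxygen may be only moderate.
   - Fallback: use (R)‑3‑PMBO‑2‑methylpropanal (Roche ester) as the acceptor for a higher‑dr Felkin–Evans aldol. Then oxidise C5 to the aldehyde and homologate to C6 by methoxymethylene Wittig/hydrolysis, reordering the late steps.
3. **Steps 2–3 (deoxygenation next to the free tertiary alcohol).** The neighbouring 2‑OH may form a cyclic thionocarbonate, which would cleave at the wrong carbon.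
   - Fallback: change the source of C8/C10 to (R)‑dimethyl malate. Set the C10 quaternary centre by Seebach self‑regeneration methylation of the pivaldehyde‑derived dioxolanone, and set C8 by syn (Narasaka–Prasad) reduction of the C8 vinyl ketone directed by the C10 hydroxyl, so no C9 deoxygenation is needed.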